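**Plan**

1. Retrosynthesis: remove the silyl group, then cut the pyran ring at O–C10 and at aryl C–CH(isobutyl). This is a formal [3+3] union of 2,4-diformylphloroglucinol with a ten-membered tertiary allylic alcohol. Ring numbering used throughout: C1 = ring CH bonded to the benzylic carbon, C4=C5 = ring alkene, C7 = carbon bearing the hydroxyisopropyl group, C10 = O-bearing quaternary carbon.
2. Enabling feature: the benzylic CH, C1 and C10 of the pyran ring form a three-carbon unit that is an allyl cation at the allylic-alcohol oxidation level. The arene has a single free CH lying between two equivalent OH groups, so a C,O-bis-nucleophile meets a 1,3-bis-electrophile with only one possible regiochemistry.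
3. Further cuts: C4=C5 (ring-closing metathesis), C1–C2 (anti-carbomagnesiation of a propargylic alcohol), C10–C1 (acetylide addition to a methyl ketone), and the C5/C10 carbonyl pair back to the ring alkene of (R)-α-terpineol.
4. Forward order: terpineol ring opened to the C5–C10 chain, then propargylic alcohol, E-alkylidene allylic alcohol, ten-membered carbocycle, pyran ring, desilylation.
5. Stereochemistry: C7 is bought with (R)-α-terpineol. The Z ring alkene comes from ring strain in the metathesis. The benzylic centre is set in the C–C bond formation of the annulation, and C1 and C10 are relayed from it in the same operation.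

Key step: step 8

Remark: the ring C=C of the target is read from the SMILES as Z (ring carbons cis). The propargylic and allylic alcohols of steps 4 to 6 are mixtures at the carbinol carbon C10, which is of no consequence because this centre is ionised in step 8.

**Route**

Step 1
Reactants: 1 (R)-α-terpineol
Product: 2 (R)-α-terpineol tert-butyldimethylsilyl ether
Conditions: TBSOTf, 2,6-lutidine, CH2Cl2, 0 → 23 °C
Reagents that add atoms: tert-butyldimethylsilyl trifluoromethanesulfonate, CC(C)(C)[Si](C)(C)OS(=O)(=O)C(F)(F)F
Why: A silyl triflate with a hindered pyridine base silylates the tertiary alcohol (silyl ether protection), so that it can neither ionise nor trap a cation in step 8; no stereocentre is touched.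

Step 2
Reactants: 2 (R)-α-terpineol tert-butyldimethylsilyl ether
Product: 4 keto aldehyde (R)-3-[2-(tert-butyldimethylsilyloxy)propan-2-yl]-6-oxoheptanal, via ozonide 3 (not isolated)
Conditions: O3, CH2Cl2, −78 °C; then Me2S, −78 → 23 °C
Reagents that add atoms: ozone, [O-][O+]=O
Why: Ozonolysis with reductive work-up cleaves the only C=C bond to the methyl ketone (C10) and the aldehyde (C5); the stereocentre is alpha to neither carbonyl and is kept.

Step 3
Reactants: 4 keto aldehyde
Product: 5 keto alkene (R)-5-[2-(tert-butyldimethylsilyloxy)propan-2-yl]oct-7-en-2-one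
Conditions: Ph3PCH3Br, KHMDS, THF, 0 °C; then 4, −78 → 0 °C
Reagents that add atoms: methyltriphenylphosphonium bromide, C[P+](c1ccccc1)(c1ccccc1)c1ccccc1.[Br-]
Why: Wittig methylenation with one equivalent of the unstabilised ylide at low temperature should take the aldehyde in preference to the methyl ketone.

Step 4
Reactants: 5 keto alkene; 6 4-methylpent-1-yne
Product: 8 propargylic alcohol (4R)-4-[2-(tert-butyldimethylsilyloxy)propan-2-yl]-7,11-dimethyldodec-1-en-8-yn-7-ol (both C7 epimers), via lithium acetylide 7 (not isolated)
Conditions: 6, n-BuLi, THF, −78 °C; then 5, −78 → 0 °C; then H2O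
Reagents that add atoms: none
Why: 1,2-Addition of a lithium acetylide to the methyl ketone should give the tertiary propargylic alcohol; the new carbinol centre forms unselectively and is erased in step 8.

Step 5
Reactants: 8 propargylic alcohol; 9 4-bromo-2-methylbut-1-ene
Product: 12 E-alkylidene tertiary allylic alcohol (4R,8E)-4-[2-(tert-butyldimethylsilyloxy)propan-2-yl]-7,11-dimethyl-8-(3-methylbut-3-en-1-yl)dodeca-1,8-dien-7-ol, via Grignard reagent 10 (not isolated), via cyclic alkenylmagnesium alkoxide 11 (not isolated)
Conditions: 9, Mg, THF; then 8, CuI (10 mol %), THF, 0 °C → reflux; then H2O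
Reagents that add atoms: none
Why: Copper-catalysed anti-carbomagnesiation of a propargylic alcohol places the alkyl group on the alkyne carbon next to the carbinol and magnesium on the distal carbon in a five-membered chelate, so protonation should leave the isobutyl group trans to the carbinol carbon (E).

Step 6
Reactants: 12 E-alkylidene tertiary allylic alcohol
Product: 13 ten-membered allylic alcohol (2E,5Z,8R)-8-[2-(tert-butyldimethylsilyloxy)propan-2-yl]-1,5-dimethyl-2-(3-methylbutylidene)cyclodec-5-en-1-ol
Conditions: Grubbs second-generation catalyst (10 mol %), toluene (1 mM), 80 °C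
Reagents that add atoms: none
Why: Ring-closing metathesis of the vinyl group with the 1,1-disubstituted alkene should give the trisubstituted ring alkene as the less strained Z isomer, while the alkylidene next to the quaternary carbinol is too hindered to take part.

Step 7
Reactants: 14 phloroglucinol
Product: 16 2,4-diformylphloroglucinol (2,4,6-trihydroxybenzene-1,3-dicarbaldehyde), via bis-iminium salt 15 (not isolated)
Conditions: POCl3, DMF, 1,4-dioxane, 0 → 23 °C; then H2O
Reagents that add atoms: N,N-dimethylformamide, CN(C)C=O; water, O
Why: Vilsmeier–Haack formylation of the electron-rich arene should stop at two formyl groups because the bis-iminium salt is deactivated and precipitates.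

Step 8
Reactants: 13 ten-membered allylic alcohol; 16 2,4-diformylphloroglucinol
Product: 18 silyl ether of the target, via C-allylated phenol 17 (not isolated)
Conditions: 16 (1.5 equiv), (±)-CSA (10 mol %), 4 Å MS, CH2Cl2/1,4-dioxane 4:1, −20 → 23 °C
Reagents that add atoms: none
Why: Acid ionises the tertiary allylic alcohol to the W-shaped allyl cation spanning C10, C1 and the future benzylic carbon, the only free ring carbon of 16 attacks its less hindered secondary terminus (Friedel–Crafts), and a flanking phenol then adds across the resulting tetrasubstituted C1=C10 alkene; the closest known reaction type is the acid-catalysed condensation of phenols with allylic alcohols or 1,3-dienes to 2,2-disubstituted chromans. The pyran ring closes 6-endo-trig, the phenolic proton going to C1 through a six-membered transition state and the oxygen to the tertiary C10, which should exclude the 5-exo dihydrobenzofuran. The benzylic centre is set in the C–C bond formation by attack on the less shielded outer face of the ring-bound cation, a face choice governed by the C7 substituent through the ring conformation. C1 and C10 are relayed from it: allylic 1,3-strain holds the benzylic H in the plane of the C1=C10 bond with the aryl group on one face, and delivery of H and O from that face to the alkene (ring carbons cis) should give the trans-fused chroman with isobutyl trans to C2. The two OH groups flanking the reacting carbon are equivalent, so only one chroman regioisomer can form. The step needs intermolecular capture to outrun transannular attack by the C4=C5 alkene; the Z geometry of that alkene, the excess of 16, the weak acid and the low temperature are meant to secure this.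

Step 9
Reactants: 18 silyl ether of the target
Product: 19 target CNP0570248.1
Conditions: HF·pyridine, pyridine, THF, 0 → 23 °C
Reagents that add atoms: none
Why: Buffered fluoride cleavage of the tertiary silyl ether should leave the aldehydes, the phenols, the tertiary aryl ether and the ring alkene untouched; no stereocentre is involved.

**Compound list**

1 | (R)-α-terpineol, 2-[(1R)-4-methylcyclohex-3-en-1-yl]propan-2-ol | CC1=CC[C@@H](CC1)C(C)(C)O | starting material
2 | (R)-α-terpineol tert-butyldimethylsilyl ether | CC1=CC[C@@H](CC1)C(C)(C)O[Si](C)(C)C(C)(C)C | intermediate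
3 | ozonide (1,2,4-trioxolane) of 2, mixture at the two new centres | CC12CC[C@@H](C(C)(C)O[Si](C)(C)C(C)(C)C)CC(O1)OO2 | intermediate
4 | (R)-3-[2-(tert-butyldimethylsilyloxy)propan-2-yl]-6-oxoheptanal | CC(=O)CC[C@H](CC=O)C(C)(C)O[Si](C)(C)C(C)(C)C | intermediate
5 | (R)-5-[2-(tert-butyldimethylsilyloxy)propan-2-yl]oct-7-en-2-one | CC(=O)CC[C@H](CC=C)C(C)(C)O[Si](C)(C)C(C)(C)C | intermediate
6 | 4-methylpent-1-yne | C#CCC(C)C | starting material
7 | lithium 4-methylpent-1-yn-1-ide | [Li]C#CCC(C)C | intermediate
8 | (4R)-4-[2-(tert-butyldimethylsilyloxy)propan-2-yl]-7,11-dimethyldodec-1-en-8-yn-7-ol, both C7 epimers | CC(O)(C#CCC(C)C)CC[C@H](CC=C)C(C)(C)O[Si](C)(C)C(C)(C)C | intermediate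
9 | 4-bromo-2-methylbut-1-ene | C=C(C)CCBr | starting material
10 | (3-methylbut-3-en-1-yl)magnesium bromide | C=C(C)CC[Mg]Br | intermediate
11 | cyclic alkenylmagnesium alkoxide (2,5-dihydro-1,2-oxamagnesole) from 8 and 10, Mg on the isobutyl-bearing alkene carbon | CC1(CC[C@H](CC=C)C(C)(C)O[Si](C)(C)C(C)(C)C)O[Mg]C(CC(C)C)=C1CCC(C)=C | intermediate
12 | (4R,8E)-4-[2-(tert-butyldimethylsilyloxy)propan-2-yl]-7,11-dimethyl-8-(3-methylbut-3-en-1-yl)dodeca-1,8-dien-7-ol, isobutyl trans to the carbinol carbon | CC(O)(CC[C@H](CC=C)C(C)(C)O[Si](C)(C)C(C)(C)C)/C(CCC(C)=C)=C/CC(C)C | intermediate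
13 | (2E,5Z,8R)-8-[2-(tert-butyldimethylsilyloxy)propan-2-yl]-1,5-dimethyl-2-(3-methylbutylidene)cyclodec-5-en-1-ol | CC1(O)CC[C@@H](C(C)(C)O[Si](C)(C)C(C)(C)C)C/C=C(/C)CC\C1=C/CC(C)C | intermediate
14 | phloroglucinol, benzene-1,3,5-triol | Oc1cc(O)cc(O)c1 | starting material
15 | bis(N,N-dimethyliminium) dichloride of 16 | C[N+](C)=Cc1c(O)cc(O)c(C=[N+](C)C)c1O.[Cl-].[Cl-] | intermediate
16 | 2,4-diformylphloroglucinol, 2,4,6-trihydroxybenzene-1,3-dicarbaldehyde | O=Cc1c(O)cc(O)c(C=O)c1O | intermediate
17 | C-allylated phenol: the diformylphloroglucinol ring bonded through its former CH carbon to the (S)-CH(isobutyl) group on C1 of the (1(10)E,4Z)-cyclodecadiene, tetrasubstituted C1=C10 with ring carbons cis | O=Cc1c(O)c(C=O)c(O)c([C@@H](CC(C)C)\C2=C(/C)CC[C@@H](C(C)(C)O[Si](C)(C)C(C)(C)C)C/C=C(/C)CC2)c1O | intermediate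
18 | 11-O-tert-butyldimethylsilyl ether of the target | C/C1=C/C[C@H](C(C)(C)O[Si](C)(C)C(C)(C)C)CC[C@@]2(C)Oc3c(C=O)c(O)c(C=O)c(O)c3[C@@H](CC(C)C)[C@@H]2CC1 | intermediate
19 | CNP0570248.1: trans-fused chroman on a (4Z)-cyclodecene, (1S,7R,10R) with (S)-benzylic carbon in the numbering used here | C/C1=C/C[C@H](C(C)(C)O)CC[C@@]2(C)Oc3c(C=O)c(O)c(C=O)c(O)c3[C@@H](CC(C)C)[C@@H]2CC1 | target

**Step count and risks**

Total step count: 9. Longest linear sequence: 8 (steps 1 to 6, 8 and 9).

Steps most likely to fail:

1. Step 8. Face selection in the C–C bond formation relative to C7 may be poor, the proton may be delivered from the other face of the C1=C10 alkene, and the allyl cation may be captured across the ring by the C4=C5 alkene or close 5-exo. The fallback sets out from 5 and comes back at 18; it replaces the annulation by a hetero-Diels–Alder reaction across a preformed E alkene. Horner–Wadsworth–Emmons olefination of 5 (triethyl phosphonoacetate, NaH) should give the ethyl (2E)-enoate F1. DIBAL-H should reduce it to the allylic alcohol F2, and PBr3 should convert this into the allylic bromide F3. Coupling with 2-methylallylmagnesium chloride should give the triene F4, and ring-closing metathesis the (1(10)E,4Z)-cyclodecadiene silyl ether F5. Heating F5 with isovaleraldehyde and 16 (NaOAc, AcOH, 80 °C) should generate the o-quinone methide F6, whose suprafacial inverse-demand cycloaddition to the E-configured C1=C10 alkene fixes the trans ring fusion and leads to 18.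

2. Step 6. Intermolecular metathesis may lead to oligomers, and closure onto the alkylidene may give a seven-membered ring. The fallback sets out from 4 and comes back at 13; it fixes the Z geometry before the ring is closed and closes the ring at C3–C4 by cross-coupling. Stork–Zhao olefination of the aldehyde of 4 with (1-iodoethylidene)triphenylphosphorane should give the (Z)-vinyl iodide ketone F7. Addition of 7 should give the propargylic alcohol F8, and copper-free anti-carbomagnesiation with vinylmagnesium chloride the 1,3-diene F9. Hydroboration of its vinyl group with 9-BBN should give the alkylborane F10, and intramolecular B-alkyl Suzuki–Miyaura coupling (Pd(dppf)Cl2, AsPh3, Cs2CO3, high dilution) should close the ring to 13.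

3. Step 5. Addition to the hindered tertiary propargylic alkoxide may be slow, and the alkylcopper may lose β-hydride so that the alkyne is reduced and not alkylated. The fallback sets out from 8 and comes back at 12; it separates the hydrometalation from the C–C bond formation. Ruthenium-catalysed hydroxyl-directed trans-hydrostannation of 8 (Bu3SnH, [Cp*RuCl]4) should give the (Z)-alkenylstannane F11 with tin next to the carbinol carbon. Iodine should convert it into the alkenyl iodide F12, and Negishi coupling with (3-methylbut-3-en-1-yl)zinc bromide F13, made from 9 and zinc, should give 12 with retention of the alkene geometry.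

Further compounds
F1 | step 8 | ethyl (2E,6R)-6-[2-(tert-butyldimethylsilyloxy)propan-2-yl]-3-methylnona-2,8-dienoate | CCOC(=O)/C=C(\C)CC[C@H](CC=C)C(C)(C)O[Si](C)(C)C(C)(C)C
F2 | step 8 | (2E,6R)-6-[2-(tert-butyldimethylsilyloxy)propan-2-yl]-3-methylnona-2,8-dien-1-ol | OC/C=C(\C)CC[C@H](CC=C)C(C)(C)O[Si](C)(C)C(C)(C)C
F3 | step 8 | (2E,6R)-1-bromo-6-[2-(tert-butyldimethylsilyloxy)propan-2-yl]-3-methylnona-2,8-diene | BrC/C=C(\C)CC[C@H](CC=C)C(C)(C)O[Si](C)(C)C(C)(C)C
F4 | step 8 | (5E,9R)-9-[2-(tert-butyldimethylsilyloxy)propan-2-yl]-2,6-dimethyldodeca-1,5,11-triene | C=C(C)CC/C=C(\C)CC[C@H](CC=C)C(C)(C)O[Si](C)(C)C(C)(C)C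
F5 | step 8 | (1(10)E,4Z,7R)-germacra-1(10),4-dien-11-ol tert-butyldimethylsilyl ether | C/C1=C/C[C@H](C(C)(C)O[Si](C)(C)C(C)(C)C)CC/C(C)=C/CC1
F6 | step 8 | o-quinone methide from 16 and isovaleraldehyde | CC(C)CC=C1C(=O)C(C=O)=C(O)C(C=O)=C1O
F7 | step 6 | (5R,7Z)-5-[2-(tert-butyldimethylsilyloxy)propan-2-yl]-8-iodonon-7-en-2-one | CC(=O)CC[C@H](C/C=C(/C)I)C(C)(C)O[Si](C)(C)C(C)(C)C
F8 | step 6 | propargylic alcohol from F7 and 7, both carbinol epimers | CC(O)(C#CCC(C)C)CC[C@H](C/C=C(/C)I)C(C)(C)O[Si](C)(C)C(C)(C)C
F9 | step 6 | 2-vinyl E-alkylidene allylic alcohol from F8 | CC(O)(CC[C@H](C/C=C(/C)I)C(C)(C)O[Si](C)(C)C(C)(C)C)/C(C=C)=C/CC(C)C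
F10 | step 6 | B-alkyl-9-borabicyclo[3.3.1]nonane from F9 | CC(O)(CC[C@H](C/C=C(/C)I)C(C)(C)O[Si](C)(C)C(C)(C)C)/C(CCB1C2CCCC1CCC2)=C/CC(C)C
F11 | step 5 | (Z)-alkenyl tributylstannane from 8, tin on the carbon next to the carbinol | CC(O)(CC[C@H](CC=C)C(C)(C)O[Si](C)(C)C(C)(C)C)/C([Sn](CCCC)(CCCC)CCCC)=C/CC(C)C
F12 | step 5 | alkenyl iodide from F11, same geometry | CC(O)(CC[C@H](CC=C)C(C)(C)O[Si](C)(C)C(C)(C)C)/C(I)=C/CC(C)C
F13 | step 5 | (3-methylbut-3-en-1-yl)zinc bromide | C=C(C)CC[Zn]Br
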